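**Strategy.** Everything rests on disconnecting C11–C12, the bond that links the allylic carbinol carbon C11 (attached to the cyclopropane ring C8–C9–C10) to C12 of the E-alkene in the C11–C14 ene-diol. In one operation a terminal alkyne (C12–C22, C14 as silyl ether) is hydroborated, transmetallated to zinc and added, under chiral amino-alcohol catalysis, to a cyclopropanecarbaldehyde (C1–C11) that already carries the intact eight-membered lactone ring; this forms C11–C12, the 11R carbinol and the 12E alkene together. The feature exploited is the secondary allylic alcohol C11 flanked by the cyclopropane ring and the C12=C13 double bond, with a lactone carbonyl that alkenylzinc reagents leave untouched.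

Key step: step 15

Remark: atoms are numbered C1–C22 along the chain (C1 lactone carbonyl, C7 lactone carbinol, C8–C10 cyclopropane, C11 and C14 carbinols); each chiral ligand or reagent enantiomer specified is assigned from the known facial sense of its parent reaction and would be exchanged for its antipode if a model run showed the opposite sense.

**Fragment A (C1–C11)**

Step 1
Reactants: 1 (E)-but-2-ene-1,4-diol
Product: 2 (E)-4-[(tert-butyldiphenylsilyl)oxy]but-2-en-1-ol
Conditions: NaH (1.0 equiv), THF, 0 °C; TBDPSCl (1.0 equiv), 0 °C to rt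
Reagents that add atoms: tert-butyl(chloro)diphenylsilane, CC(C)(C)[Si](Cl)(c1ccccc1)c1ccccc1
Why: O-silylation of the monosodium alkoxide of a symmetrical diol should stop at the mono-ether because the mono-alkoxide is sparingly soluble and reacts as it forms; no stereocenter is created.

Step 2
Reactants: 2 (E)-4-[(tert-butyldiphenylsilyl)oxy]but-2-en-1-ol
Product: 3 [(1R,2R)-2-{[(tert-butyldiphenylsilyl)oxy]methyl}cyclopropyl]methanol
Conditions: Zn(CH2I)2·DME (from Et2Zn, CH2I2 and DME), (4S,5S)-2-butyl-N,N,N',N'-tetramethyl-1,3,2-dioxaborolane-4,5-dicarboxamide (1.2 equiv), CH2Cl2, −10 °C to rt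
Reagents that add atoms: diiodomethane, ICI
Why: Charette asymmetric cyclopropanation (Simmons–Smith type), in which the zinc alkoxide bound to the chiral dioxaborolane directs methylene transfer to one alkene face, the E geometry becomes the trans ring, and the (4S,5S) ligand (antipode of the one that converts cinnamyl alcohol into (1S,2S)-2-phenylcyclopropylmethanol) should set C8 and C10 as R,R.

Step 3
Reactants: 3 [(1R,2R)-2-{[(tert-butyldiphenylsilyl)oxy]methyl}cyclopropyl]methanol
Product: 5 (1R)-1-[(1R,2R)-2-{[(tert-butyldiphenylsilyl)oxy]methyl}cyclopropyl]but-3-en-1-ol, via cyclopropanecarbaldehyde 4 (not isolated)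
Conditions: allyl acetate, [Ir(cod)Cl]2 (2.5 mol%), (R)-Cl,MeO-BIPHEP (5 mol%), 4-chloro-3-nitrobenzoic acid (10 mol%), Cs2CO3 (20 mol%), THF, 100 °C, sealed tube
Reagents that add atoms: allyl acetate, C=CCOC(C)=O
Why: Krische transfer-hydrogenative carbonyl allylation from the alcohol oxidation level, in which the primary alcohol is dehydrogenated to aldehyde 4 and this is allylated by the chiral allyliridium C,O-benzoate complex through a closed chair transition state; the (R)-ligand is expected to deliver allyl to the Re face and set C7 as R under catalyst control, while the cyclopropane α-carbon is not prone to epimerisation.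

Step 4
Reactants: 5 (1R)-1-[(1R,2R)-2-{[(tert-butyldiphenylsilyl)oxy]methyl}cyclopropyl]but-3-en-1-ol; 6 pent-4-enoyl chloride
Product: 7 (1R)-1-[(1R,2R)-2-{[(tert-butyldiphenylsilyl)oxy]methyl}cyclopropyl]but-3-en-1-yl pent-4-enoate
Conditions: Et3N, DMAP (cat.), CH2Cl2, 0 °C to rt
Reagents that add atoms: none
Why: DMAP-catalysed acylation of a secondary alcohol under basic conditions avoids ionisation at the cyclopropylcarbinyl position and leaves C7 untouched.

Step 5
Reactants: 7 (1R)-1-[(1R,2R)-2-{[(tert-butyldiphenylsilyl)oxy]methyl}cyclopropyl]but-3-en-1-yl pent-4-enoate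
Product: 8 (5Z,8R)-8-[(1R,2R)-2-{[(tert-butyldiphenylsilyl)oxy]methyl}cyclopropyl]-3,4,7,8-tetrahydro-2H-oxocin-2-one
Conditions: second-generation Grubbs catalyst (5–10 mol%), CH2Cl2 (1 mM), 40 °C
Reagents that add atoms: none
Why: Ring-closing olefin metathesis of the two terminal alkenes should close the eight-membered lactone with loss of ethene, the ring size enforcing the Z geometry at C4=C5 and high dilution suppressing oligomerisation.

Step 6
Reactants: 8 (5Z,8R)-8-[(1R,2R)-2-{[(tert-butyldiphenylsilyl)oxy]methyl}cyclopropyl]-3,4,7,8-tetrahydro-2H-oxocin-2-one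
Product: 9 (5Z,8R)-8-[(1R,2R)-2-(hydroxymethyl)cyclopropyl]-3,4,7,8-tetrahydro-2H-oxocin-2-one
Conditions: Bu4NF, AcOH, THF, 0 °C to rt
Reagents that add atoms: none
Why: Fluoride-mediated cleavage of the silyl ether, buffered with acetic acid so that no free alkoxide opens the lactone.

Step 7
Reactants: 9 (5Z,8R)-8-[(1R,2R)-2-(hydroxymethyl)cyclopropyl]-3,4,7,8-tetrahydro-2H-oxocin-2-one
Product: 10 (1R,2R)-2-[(2R,4Z)-8-oxo-3,6,7,8-tetrahydro-2H-oxocin-2-yl]cyclopropane-1-carbaldehyde
Conditions: Dess–Martin periodinane, NaHCO3, CH2Cl2, 0 °C to rt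
Reagents that add atoms: none
Why: Dess–Martin oxidation of the primary alcohol under buffered conditions should give the trans cyclopropane aldehyde, which is configurationally stable at C10.

**Fragment B (C12–C22)**

Step 8
Reactants: 11 3-(trimethylsilyl)prop-2-ynal
Product: 12 (3S)-1-(trimethylsilyl)hex-5-en-1-yn-3-ol
Conditions: (−)-Ipc2BOMe, CH2=CHCH2MgBr, Et2O, 0 °C to rt; then 11, −78 °C; 2-aminoethanol work-up
Reagents that add atoms: allylmagnesium bromide, C=CC[Mg]Br
Why: Brown asymmetric allylboration through a chair Zimmerman–Traxler transition state, in which the allylborane derived from (+)-α-pinene attacks the Si face of the aldehyde and thereby sets the future C14 as S under reagent control.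

Step 9
Reactants: 12 (3S)-1-(trimethylsilyl)hex-5-en-1-yn-3-ol
Product: 13 tert-butyl(dimethyl){[(3S)-1-(trimethylsilyl)hex-5-en-1-yn-3-yl]oxy}silane
Conditions: TBSCl, imidazole, DMF, rt
Reagents that add atoms: tert-butyl(chloro)dimethylsilane, CC(C)(C)[Si](C)(C)Cl
Why: Imidazole-promoted silylation of a secondary propargylic alcohol occurs at oxygen and leaves the stereocenter untouched.

Step 10
Reactants: 13 tert-butyl(dimethyl){[(3S)-1-(trimethylsilyl)hex-5-en-1-yn-3-yl]oxy}silane
Product: 15 (3S)-3-[(tert-butyldimethylsilyl)oxy]-5-(trimethylsilyl)pent-4-ynal, via ozonide 14 (not isolated)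
Conditions: O3, CH2Cl2, −78 °C (Sudan red indicator); then PPh3, −78 °C to rt
Reagents that add atoms: ozone, [O-][O+]=O
Why: Ozonolysis with reductive work-up cleaves the terminal alkene far faster than the silyl-capped alkyne, the indicator preventing over-oxidation.

Step 11
Reactants: 16 (Z)-hex-3-en-1-ol
Product: 17 (Z)-1-iodohex-3-ene
Conditions: I2, PPh3, imidazole, CH2Cl2, 0 °C to rt
Reagents that add atoms: iodine, II
Why: Appel-type iodination of a primary alcohol proceeds by SN2 displacement of the oxyphosphonium group and does not touch the Z-alkene.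

Step 12
Reactants: 17 (Z)-1-iodohex-3-ene
Product: 18 [(Z)-hex-3-en-1-yl]triphenylphosphonium iodide
Conditions: PPh3, MeCN, reflux
Reagents that add atoms: triphenylphosphine, c1ccc(cc1)P(c1ccccc1)c1ccccc1
Why: SN2 quaternisation of triphenylphosphine by a primary iodide gives the Wittig salt.

Step 13
Reactants: 18 [(Z)-hex-3-en-1-yl]triphenylphosphonium iodide; 15 (3S)-3-[(tert-butyldimethylsilyl)oxy]-5-(trimethylsilyl)pent-4-ynal
Product: 20 tert-butyl(dimethyl){[(3S,5Z,8Z)-1-(trimethylsilyl)undeca-5,8-dien-1-yn-3-yl]oxy}silane, via phosphonium ylide 19 (not isolated)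
Conditions: NaN(SiMe3)2, THF, −78 °C; then 15, −78 to 0 °C
Reagents that add atoms: none
Why: Wittig olefination with a non-stabilised ylide under salt-free, low-temperature conditions should give the Z-alkene C16=C17 by kinetic control, fast addition at −78 °C outrunning β-elimination of the silyloxy group.

Step 14
Reactants: 20 tert-butyl(dimethyl){[(3S,5Z,8Z)-1-(trimethylsilyl)undeca-5,8-dien-1-yn-3-yl]oxy}silane
Product: 21 tert-butyl(dimethyl){[(3S,5Z,8Z)-undeca-5,8-dien-1-yn-3-yl]oxy}silane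
Conditions: K2CO3, MeOH, rt
Reagents that add atoms: none
Why: Methanolysis of the C(sp)–Si bond removes the alkynyl trimethylsilyl group selectively, the silyl ether being stable to these conditions.

**Fragment union and completion**

Step 15
Reactants: 21 tert-butyl(dimethyl){[(3S,5Z,8Z)-undeca-5,8-dien-1-yn-3-yl]oxy}silane; 10 (1R,2R)-2-[(2R,4Z)-8-oxo-3,6,7,8-tetrahydro-2H-oxocin-2-yl]cyclopropane-1-carbaldehyde
Product: 24 (5Z,8R)-8-[(1R,2R)-2-{(1R,2E,4S,6Z,9Z)-4-[(tert-butyldimethylsilyl)oxy]-1-hydroxydodeca-2,6,9-trien-1-yl}cyclopropyl]-3,4,7,8-tetrahydro-2H-oxocin-2-one, via alkenylborane 22 (not isolated), via alkenylzinc 23 (not isolated)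
Conditions: 21 (1.3 equiv), (C6H11)2BH (from BH3·SMe2 and cyclohexene, 1.3 equiv), toluene, 0 °C to rt; Me2Zn, −78 °C; (+)-MIB [(2R)-3-exo-morpholinoisoborneol, 5 mol%], then 10 added slowly, −20 to 0 °C; aq. NH4Cl
Reagents that add atoms: none
Why: syn-Hydroboration of the terminal alkyne of 21 by the hindered dialkylborane should give the (E)-alkenylborane 22 with boron at C12, boron-to-zinc exchange with Me2Zn gives alkenyl(methyl)zinc 23, and the zinc amino-alkoxide formed from (+)-MIB binds both 23 and aldehyde 10 in a bimetallic chair-like transition state that transfers the alkenyl group to the carbonyl carbon, forming C11–C12. The closest known reaction type is the Oppolzer alkenylzinc addition to aldehydes in its amino-alcohol-catalysed form; no ring is closed. The new stereocenter C11 is set as R by the ligand, (+)-MIB being the antipode of the ligand that sends alkyl and alkenyl groups to the Si face, so that attack should occur on the Re face of 10; the trans-cyclopropane α-carbon C10 exerts only a weak intrinsic bias, which lets catalyst control dominate. The 12E geometry follows from syn addition of B–H and retention in transmetallation and addition, and C14 (S) is carried through unchanged. The step needs hydroboration of the alkyne in preference to the two Z-alkenes (secured by a near-stoichiometric charge of a bulky borane that is sluggish toward 1,2-disubstituted alkenes), alkenyl rather than methyl transfer (intrinsically faster from mixed zinc reagents) and attack at the aldehyde rather than the lactone carbonyl (alkenylzinc reagents do not add to esters).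

Step 16
Reactants: 24 (5Z,8R)-8-[(1R,2R)-2-{(1R,2E,4S,6Z,9Z)-4-[(tert-butyldimethylsilyl)oxy]-1-hydroxydodeca-2,6,9-trien-1-yl}cyclopropyl]-3,4,7,8-tetrahydro-2H-oxocin-2-one
Product: 25 (5Z,8R)-8-{(1R,2R)-2-[(1R,2E,4S,6Z,9Z)-1,4-dihydroxydodeca-2,6,9-trien-1-yl]cyclopropyl}-3,4,7,8-tetrahydro-2H-oxocin-2-one
Conditions: Bu4NF, AcOH, THF, 0 °C to rt
Reagents that add atoms: none
Why: Buffered fluoride desilylation frees the C14 hydroxyl without acid (which would ionise the allylic and cyclopropylcarbinyl alcohols) and without strong base (which would open the lactone).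

**Compound list**

1 | (E)-but-2-ene-1,4-diol | OC/C=C/CO | starting material
2 | (E)-4-[(tert-butyldiphenylsilyl)oxy]but-2-en-1-ol | OC/C=C/CO[Si](c1ccccc1)(c1ccccc1)C(C)(C)C | intermediate
3 | [(1R,2R)-2-{[(tert-butyldiphenylsilyl)oxy]methyl}cyclopropyl]methanol | CC(C)(C)[Si](c1ccccc1)(c1ccccc1)OC[C@@H]1C[C@H]1CO | intermediate
4 | (1R,2R)-2-{[(tert-butyldiphenylsilyl)oxy]methyl}cyclopropane-1-carbaldehyde | CC(C)(C)[Si](c1ccccc1)(c1ccccc1)OC[C@@H]1C[C@H]1C=O | intermediate
5 | (1R)-1-[(1R,2R)-2-{[(tert-butyldiphenylsilyl)oxy]methyl}cyclopropyl]but-3-en-1-ol | CC(C)(C)[Si](c1ccccc1)(c1ccccc1)OC[C@@H]1C[C@H]1[C@H](O)CC=C | intermediate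
6 | pent-4-enoyl chloride | C=CCCC(=O)Cl | starting material
7 | (1R)-1-[(1R,2R)-2-{[(tert-butyldiphenylsilyl)oxy]methyl}cyclopropyl]but-3-en-1-yl pent-4-enoate | CC(C)(C)[Si](c1ccccc1)(c1ccccc1)OC[C@@H]1C[C@H]1[C@H](OC(=O)CCC=C)CC=C | intermediate
8 | (5Z,8R)-8-[(1R,2R)-2-{[(tert-butyldiphenylsilyl)oxy]methyl}cyclopropyl]-3,4,7,8-tetrahydro-2H-oxocin-2-one | CC(C)(C)[Si](c1ccccc1)(c1ccccc1)OC[C@@H]1C[C@H]1[C@H]1C/C=C\CCC(=O)O1 | intermediate
9 | (5Z,8R)-8-[(1R,2R)-2-(hydroxymethyl)cyclopropyl]-3,4,7,8-tetrahydro-2H-oxocin-2-one | OC[C@@H]1C[C@H]1[C@H]1C/C=C\CCC(=O)O1 | intermediate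
10 | (1R,2R)-2-[(2R,4Z)-8-oxo-3,6,7,8-tetrahydro-2H-oxocin-2-yl]cyclopropane-1-carbaldehyde | O=C[C@@H]1C[C@H]1[C@H]1C/C=C\CCC(=O)O1 | intermediate
11 | 3-(trimethylsilyl)prop-2-ynal | C[Si](C)(C)C#CC=O | starting material
12 | (3S)-1-(trimethylsilyl)hex-5-en-1-yn-3-ol | C=CC[C@H](O)C#C[Si](C)(C)C | intermediate
13 | tert-butyl(dimethyl){[(3S)-1-(trimethylsilyl)hex-5-en-1-yn-3-yl]oxy}silane | C=CC[C@H](O[Si](C)(C)C(C)(C)C)C#C[Si](C)(C)C | intermediate
14 | 3-{(2S)-2-[(tert-butyldimethylsilyl)oxy]-4-(trimethylsilyl)but-3-yn-1-yl}-1,2,4-trioxolane (secondary ozonide of 13, mixture at the ring carbon) | C1OC(C[C@H](O[Si](C)(C)C(C)(C)C)C#C[Si](C)(C)C)OO1 | intermediate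
15 | (3S)-3-[(tert-butyldimethylsilyl)oxy]-5-(trimethylsilyl)pent-4-ynal | O=CC[C@H](O[Si](C)(C)C(C)(C)C)C#C[Si](C)(C)C | intermediate
16 | (Z)-hex-3-en-1-ol | CC/C=C\CCO | starting material
17 | (Z)-1-iodohex-3-ene | CC/C=C\CCI | intermediate
18 | [(Z)-hex-3-en-1-yl]triphenylphosphonium iodide | CC/C=C\CC[P+](c1ccccc1)(c1ccccc1)c1ccccc1.[I-] | intermediate
19 | [(Z)-hex-3-en-1-ylidene]triphenylphosphorane | CC/C=C\CC=P(c1ccccc1)(c1ccccc1)c1ccccc1 | intermediate
20 | tert-butyl(dimethyl){[(3S,5Z,8Z)-1-(trimethylsilyl)undeca-5,8-dien-1-yn-3-yl]oxy}silane | CC/C=C\C/C=C\C[C@H](O[Si](C)(C)C(C)(C)C)C#C[Si](C)(C)C | intermediate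
21 | tert-butyl(dimethyl){[(3S,5Z,8Z)-undeca-5,8-dien-1-yn-3-yl]oxy}silane | CC/C=C\C/C=C\C[C@H](O[Si](C)(C)C(C)(C)C)C#C | intermediate
22 | dicyclohexyl{(1E,3S,5Z,8Z)-3-[(tert-butyldimethylsilyl)oxy]undeca-1,5,8-trien-1-yl}borane | CC/C=C\C/C=C\C[C@H](O[Si](C)(C)C(C)(C)C)/C=C/B(C1CCCCC1)C1CCCCC1 | intermediate
23 | methyl{(1E,3S,5Z,8Z)-3-[(tert-butyldimethylsilyl)oxy]undeca-1,5,8-trien-1-yl}zinc | CC/C=C\C/C=C\C[C@H](O[Si](C)(C)C(C)(C)C)/C=C/[Zn]C | intermediate
24 | (5Z,8R)-8-[(1R,2R)-2-{(1R,2E,4S,6Z,9Z)-4-[(tert-butyldimethylsilyl)oxy]-1-hydroxydodeca-2,6,9-trien-1-yl}cyclopropyl]-3,4,7,8-tetrahydro-2H-oxocin-2-one | CC/C=C\C/C=C\C[C@H](O[Si](C)(C)C(C)(C)C)/C=C/[C@@H](O)[C@@H]1C[C@H]1[C@H]1C/C=C\CCC(=O)O1 | intermediate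
25 | (5Z,8R)-8-{(1R,2R)-2-[(1R,2E,4S,6Z,9Z)-1,4-dihydroxydodeca-2,6,9-trien-1-yl]cyclopropyl}-3,4,7,8-tetrahydro-2H-oxocin-2-one | CC/C=C\C/C=C\C[C@H](O)/C=C/[C@@H](O)[C@@H]1C[C@H]1[C@H]1C/C=C\CCC(=O)O1 | target

**Count**

Total step count: 16. Longest linear sequence: 9 steps (steps 1–7, 15 and 16).

**Steps most likely to fail**

Step 15. The catalyst may fail to override the aldehyde's own facial preference, giving poor facial selectivity at C11, or the borane may also add to the Z-alkenes and erode the alkenylzinc. The fallback sets out from 21: hydrozirconation with Cp2Zr(H)Cl followed by iodinolysis with I2 would give tert-butyl{[(1E,3S,5Z,8Z)-1-iodoundeca-1,5,8-trien-3-yl]oxy}dimethylsilane F1. Nozaki–Hiyama–Kishi coupling of F1 with 10 (CrCl2, NiCl2 cat., DMSO/THF, rt) forms the same C11–C12 bond without a borane and should give 24 mixed with its 11S epimer (5Z,8R)-8-[(1R,2R)-2-{(1S,2E,4S,6Z,9Z)-4-[(tert-butyldimethylsilyl)oxy]-1-hydroxydodeca-2,6,9-trien-1-yl}cyclopropyl]-3,4,7,8-tetrahydro-2H-oxocin-2-one F2. The mixture is oxidised with Dess–Martin periodinane to the cyclopropyl enone (5Z,8R)-8-[(1R,2R)-2-{(2E,4S,6Z,9Z)-4-[(tert-butyldimethylsilyl)oxy]dodeca-2,6,9-trienoyl}cyclopropyl]-3,4,7,8-tetrahydro-2H-oxocin-2-one F3. Reagent-controlled reduction of F3 (2-methyl-CBS-oxazaborolidine enantiomer as required for 11R, catecholborane, toluene, −78 °C, the alkenyl arm acting as the larger group) comes back to the route at 24.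

Step 5. Intermolecular metathesis (dimerisation, oligomerisation) may outrun closure of the strained medium ring, or the catalyst may isomerise the terminal alkenes. The fallback sets out from 5 and closes the ring at the ester C–O bond instead. Silylation (Et3SiCl, imidazole) would give tert-butyl({(1R,2R)-2-[(1R)-1-(triethylsilyloxy)but-3-en-1-yl]cyclopropyl}methoxy)diphenylsilane F4. Ozonolysis (O3, then PPh3) gives (3R)-3-[(1R,2R)-2-{[(tert-butyldiphenylsilyl)oxy]methyl}cyclopropyl]-3-(triethylsilyloxy)propanal F5. A Z-selective Wittig reaction with (3-carboxypropyl)triphenylphosphonium bromide and NaN(SiMe3)2 gives (4Z,7R)-7-[(1R,2R)-2-{[(tert-butyldiphenylsilyl)oxy]methyl}cyclopropyl]-7-(triethylsilyloxy)hept-4-enoic acid F6. Mild acid (AcOH, THF, H2O) removes the triethylsilyl group to give (4Z,7R)-7-[(1R,2R)-2-{[(tert-butyldiphenylsilyl)oxy]methyl}cyclopropyl]-7-hydroxyhept-4-enoic acid F7. Yamaguchi lactonisation (2,4,6-trichlorobenzoyl chloride, Et3N; DMAP, toluene, high dilution) comes back to the route at 8.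

Step 3. Dehydrogenation of the hindered cyclopropylmethanol may stall, or a mismatched pairing of catalyst and substrate may give poor facial selectivity at C7. The fallback sets out from 3: Swern oxidation ((COCl)2, DMSO, Et3N, CH2Cl2, −78 °C) gives aldehyde 4, now isolated. Brown allylboration with the reagent made from (+)-Ipc2BOMe and CH2=CHCH2MgBr (Et2O, −78 °C, Re-face attack, 2-aminoethanol work-up) comes back to the route at 5; this fallback makes no new compound (F0).

**Further compounds**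

F1 | step 15 | tert-butyl{[(1E,3S,5Z,8Z)-1-iodoundeca-1,5,8-trien-3-yl]oxy}dimethylsilane | CC/C=C\C/C=C\C[C@H](O[Si](C)(C)C(C)(C)C)/C=C/I
F2 | step 15 | (5Z,8R)-8-[(1R,2R)-2-{(1S,2E,4S,6Z,9Z)-4-[(tert-butyldimethylsilyl)oxy]-1-hydroxydodeca-2,6,9-trien-1-yl}cyclopropyl]-3,4,7,8-tetrahydro-2H-oxocin-2-one | CC/C=C\C/C=C\C[C@H](O[Si](C)(C)C(C)(C)C)/C=C/[C@H](O)[C@@H]1C[C@H]1[C@H]1C/C=C\CCC(=O)O1
F3 | step 15 | (5Z,8R)-8-[(1R,2R)-2-{(2E,4S,6Z,9Z)-4-[(tert-butyldimethylsilyl)oxy]dodeca-2,6,9-trienoyl}cyclopropyl]-3,4,7,8-tetrahydro-2H-oxocin-2-one | CC/C=C\C/C=C\C[C@H](O[Si](C)(C)C(C)(C)C)/C=C/C(=O)[C@@H]1C[C@H]1[C@H]1C/C=C\CCC(=O)O1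
F4 | step 5 | tert-butyl({(1R,2R)-2-[(1R)-1-(triethylsilyloxy)but-3-en-1-yl]cyclopropyl}methoxy)diphenylsilane | CC(C)(C)[Si](c1ccccc1)(c1ccccc1)OC[C@@H]1C[C@H]1[C@H](O[Si](CC)(CC)CC)CC=C
F5 | step 5 | (3R)-3-[(1R,2R)-2-{[(tert-butyldiphenylsilyl)oxy]methyl}cyclopropyl]-3-(triethylsilyloxy)propanal | CC(C)(C)[Si](c1ccccc1)(c1ccccc1)OC[C@@H]1C[C@H]1[C@H](O[Si](CC)(CC)CC)CC=O
F6 | step 5 | (4Z,7R)-7-[(1R,2R)-2-{[(tert-butyldiphenylsilyl)oxy]methyl}cyclopropyl]-7-(triethylsilyloxy)hept-4-enoic acid | CC(C)(C)[Si](c1ccccc1)(c1ccccc1)OC[C@@H]1C[C@H]1[C@H](O[Si](CC)(CC)CC)C/C=C\CCC(=O)O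
F7 | step 5 | (4Z,7R)-7-[(1R,2R)-2-{[(tert-butyldiphenylsilyl)oxy]methyl}cyclopropyl]-7-hydroxyhept-4-enoic acid | CC(C)(C)[Si](c1ccccc1)(c1ccccc1)OC[C@@H]1C[C@H]1[C@H](O)C/C=C\CCC(=O)O
F0 | step 3 | none | none
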